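## Analysis of the target

Atoms carry labdane numbers: ring A is C1–C5 with C10, ring B is C5–C10, C17 sits on C8, C18 and C19 on C4, C20 on C10, and C11–C16 form the chain on C9.

Target 28 is an ent-labdane: a trans-fused decalin with a gem-dimethyl group at C4, a secondary hydroxyl at C3, an angular methyl on C10 and a formyl group (C17) on C8. C9 carries the chain C11–C12–C13(C16)=C14–C15, which ends as a methyl (13Z)-enoate. There are five stereocentres (3R,5S,8S,9R,10S); C8, C9, C10 and C5 are contiguous around ring B and C10 is quaternary. C11 is cis to C20, C17 is trans to C11, H-5 is trans to C20 and the hydroxyl is cis to C20. In the chair–chair decalin every substituent except the angular methyl is therefore equatorial, so C8 and C3 have their thermodynamically preferred configurations. The aldehyde is enolisable at C8, and that carbon is five atoms from the electrophilic C13. Base would thus threaten epimerisation or closure of a cyclopentane by intramolecular Michael addition, and the Z-enoate itself can isomerise. The difficulties are the quaternary C10 between two stereocentres, the absolute configuration, the trisubstituted Z-alkene, and three oxygen functions at three oxidation levels. The strategy rests on one feature: C8, C9 and C10 are the γ, β and α carbons of a 2-methylcyclohex-2-enone whose carbonyl carbon is C5. Ring B is therefore enone 7 in latent form, C9 asks for a nucleophile (C11), C10 for an electrophile (C1), and the C5 carbonyl remains to close ring A.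

## Retrosynthetic reasoning

**C17 oxidation level and the silyl ethers.** The aldehyde is made last, from the primary alcohol of diol 27, because an enolisable aldehyde 1,5 to a Michael acceptor would not survive amide bases, cuprates or basic fluoride. Diol 27 comes from bis-silyl ether 26 by one acidic fluoride step. The forward reaction must oxidise a primary alcohol next to a hindered secondary one, which an oxoammonium oxidant does.

**C13–C16 and C14–C15.** The Z-alkene is cut at the C13–methyl bond, which leads to ynoate 25. The cut is not made at C13=C14, since olefination of methyl ketone 22 gives no control of geometry. Syn-addition of a methylcopper reagent to the triple bond fixes the geometry by mechanism. Ynoate 25 is cut at C14–C15 (acylation of acetylide 24) and traced through enol phosphate 23 to methyl ketone 22, the Wacker product of terminal alkene 21. The gain is that the chain travels through all reducing steps as an inert butenyl group.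

**C3–O, C4–methyl and C5–H.** Silyl ether 21 comes from alcohol 20 and this from ketone 19 by hydride delivery. Ketone 19 is cut at one C4–methyl bond and at C5–H, back to enone 17 through enolate 18. Reductive alkylation sets the trans ring fusion and the quaternary C4 in one operation, and it uses exactly the enone that ring closure provides.

**C4=C5, closure of ring A.** Enone 17 is opened to the 1,5-diketone 16. The cut is placed here because a 1,5-diketone is the direct product of Michael chemistry at C10. The forward aldol condensation has only one productive mode, the six-membered closure onto C5.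

**C9–C11 and C1–C10, the key disconnection.** Diketone 16 is cut at the two bonds that flank the quaternary carbon, giving enone 7, Grignard reagent 13 and silyl enone 12. Both bonds end on the β and α carbons of 7, so one conjugate addition followed by trapping of enolate 14 forms both. Silyl diketone 15 is the primary adduct. Any other pair of cuts would build C10 and its neighbours in separate steps. The gain is convergence and the relay of one stereocentre (C8) to C9 and C10. The forward step must give 1,4-addition anti to the C8 arm and capture of the enolate anti to the new chain.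

**C10–C20 and the C8 stereocentre.** Enone 7 is cut at the methyl–alkene bond to iodoenone 6 (cross-coupling) and this to enone 5. Enone 5 comes from silyl enol ether 4 by dehydrogenation, and 4 from the achiral ketone 2 through lithium enolate 3 by deprotonation with a chiral lithium amide. Ketone 2 is the silyl ether of commercial keto alcohol 1. The stereocentre is introduced where the molecule is smallest.

**The annulation reagent.** Silyl enone 12 is cut at its carbonyl: oxidation of carbinol 11, which is the adduct of Grignard reagent 10 (from bromide 8) and aldehyde 9.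

## Alternatives that were turned down

**Alternative 1:** The cuts are C8–C9 and C11–C12. A finished ring A carrying a vinyl group on C10 and a methyl-substituted dienyl chain would undergo a thermal intramolecular Diels–Alder reaction to the tricyclic silyl ether A1. This closes ring B and an auxiliary cyclohexene. Ozonolysis of its C13=C14 bond would then turn C14 into the formyl carbon on C8 and C13 into a methyl ketone at the end of the chain.
- For: two C–C bonds, ring B and the C8/C9 pair arise in one step without organometallic reagents. One cleavage gives both carbonyl groups. In bonds formed per step it is stronger than the chosen route.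
- Against: diene and dienophile are both unactivated and the dienophile sits on a quaternary carbon, so forcing temperatures are needed. The trans-anti-trans adduct is only one of several possible transition-state outcomes.
- Against: after cleavage the more reactive carbonyl (the aldehyde) is the one to be kept. The Z-enoate must then come from a two-carbon olefination of a methyl ketone, for which there is no dependable geometric control.
- Against: the chiral ring A precursor with C5 and C10 already set needs its own asymmetric synthesis.
- Comparison: the chosen route sets C9 and C10 at low temperature from one small stereocentre and solves the alkene geometry by syn-carbocupration.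

**Alternative 2:** The cut is C9–C10. A phenol that becomes ring A (oxygen at C3, methyls at C4 and C10) carries a tether ending in an allylic carbonate. With a zerovalent palladium catalyst and a chiral diphosphine, the para carbon would attack the π-allyl unit and close ring B as the cross-conjugated dienone A2.
- For: it is catalytic in the chiral source, starts from cheap aromatics, and brings the C3 oxygen and one C4 methyl with ring A. On economy of chirality it is stronger than the chosen route, which spends a stoichiometric chiral amide.
- Against: the tether already contains C8, so two new centres (C9, C10) form next to an existing one and catalyst control may oppose substrate control. O-allylation and ortho attack compete.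
- Against: A2 still needs selective reduction of C1=C2, reductive methylation across C4=C5 and reduction at C3. Its vinyl group supplies only C11 and C12, so three chain carbons and the Z-alkene remain to be added.
- Comparison: the chosen route sets the ring B centres by the well-understood trans rules of cuprate addition and enolate capture. It also delivers four chain carbons in the key step.

**Alternative 3:** The cuts are C12–C13 and C14–C15. Andrographolide A4, a commercial ent-labdane lactone, would be degraded to a decalin with a two-carbon chain ending in a C12 halide, C17 as a dimethyl acetal and C3 as a silyl ether. Its C12 alkylcopper reagent would add syn to a three-carbon terminal alkyne, and the alkenylcopper would be acylated by a chloroformate to give A3.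
- For: C3, C5, C9 and C10 come from the chiral pool with the correct absolute configuration. On stereochemical security of the ring it is stronger than the chosen route. The Z-geometry follows from syn-addition as reliably as in the chosen route, and two bonds form at once.
- Against: A4 must first lose its C19 hydroxyl, a neopentyl deoxygenation beside the C3 carbinol. Hydroboration of its C8 exocyclic alkene is expected to place C17 on the axial side, so C8 would need epimerisation at the aldehyde stage.
- Against: four lactone carbons must be excised, and the organocopper reagent is made stoichiometrically from a late, valuable intermediate.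
- Comparison: the chosen route is independent of natural supply, gives either enantiomer by choice of the amide, and needs fewer functional-group changes on ring A.

Key step: step 8

Assumption on supply: keto alcohol 1, bromide 8, aldehyde 9, the THF solution of Grignard reagent 13 and both enantiomers of bis(1-phenylethyl)amine are taken as purchased.

Assumption on the sense of induction in step 2: the (R,R)-amide is taken to give the (S)-enol ether 4, as with other 4-substituted cyclohexanones; if the opposite sense is found, the (S,S)-amine is used and nothing else changes.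

## Route

Step 1
Reactants: 1 4-(hydroxymethyl)cyclohexan-1-one
Product: 2 4-{[(tert-butyldimethylsilyl)oxy]methyl}cyclohexan-1-one
Conditions: t-BuMe2SiCl, imidazole, DMF, 0 °C to rt
Reagents that add atoms: tert-butyldimethylsilyl chloride, CC(C)(C)[Si](C)(C)Cl
Why: Silylation of a primary alcohol through the N-silylimidazolium species; the ketone is untouched and the bulky silyl ether later serves as the directing arm on C8.

Step 2
Reactants: 2 4-{[(tert-butyldimethylsilyl)oxy]methyl}cyclohexan-1-one
Product: 4 (S)-tert-butyldimethyl({4-[(trimethylsilyl)oxy]cyclohex-3-en-1-yl}methoxy)silane, via lithium enolate 3 (not isolated)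
Conditions: (R,R)-bis(1-phenylethyl)amine, n-BuLi, THF, −78 °C; Me3SiCl; then 2, −100 °C; Et3N, aq NaHCO3
Reagents that add atoms: chlorotrimethylsilane, C[Si](C)(C)Cl
Why: Enantioselective deprotonation of a prochiral 4-substituted cyclohexanone by a C2-symmetric chiral lithium amide, which removes one of the two enantiotopic axial α-hydrogens; the silyl chloride already in the flask captures enolate 3 before it can equilibrate. This step creates the C8 stereocentre (S), the only one that comes from a chiral reagent.

Step 3
Reactants: 4 (S)-tert-butyldimethyl({4-[(trimethylsilyl)oxy]cyclohex-3-en-1-yl}methoxy)silane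
Product: 5 (S)-4-{[(tert-butyldimethylsilyl)oxy]methyl}cyclohex-2-en-1-one
Conditions: Pd(OAc)2, MeCN, rt
Reagents that add atoms: none
Why: Saegusa–Ito oxidation: the enol ether hands its enolate to divalent palladium and β-hydride elimination gives the enone. The double bond can form only on the side of the former enol ether, so the sense of the desymmetrisation is carried into 5, and the stereocentre is not touched under these neutral conditions.

Step 4
Reactants: 5 (S)-4-{[(tert-butyldimethylsilyl)oxy]methyl}cyclohex-2-en-1-one
Product: 6 (S)-4-{[(tert-butyldimethylsilyl)oxy]methyl}-2-iodocyclohex-2-en-1-one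
Conditions: I2, pyridine, CH2Cl2, 0 °C to rt
Reagents that add atoms: iodine, II
Why: α-Iodination of a cyclic enone by conjugate addition of pyridine, iodination of the resulting enolate and loss of pyridine (addition–elimination); the weak base does not deprotonate the γ-stereocentre.

Step 5
Reactants: 6 (S)-4-{[(tert-butyldimethylsilyl)oxy]methyl}-2-iodocyclohex-2-en-1-one
Product: 7 (S)-4-{[(tert-butyldimethylsilyl)oxy]methyl}-2-methylcyclohex-2-en-1-one
Conditions: MeZnCl, Pd(PPh3)4 (cat.), THF, rt to 45 °C
Reagents that add atoms: methylzinc chloride, C[Zn]Cl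
Why: Negishi coupling: oxidative addition of zerovalent palladium into the alkenyl C–I bond, transmetalation from zinc and reductive elimination form C10–C20. The neutral, base-free medium avoids deconjugation of the enone and so racemisation at C8.

Step 6
Reactants: 8 (1-bromovinyl)trimethylsilane; 9 propanal
Product: 11 2-(trimethylsilyl)pent-1-en-3-ol, via silylvinyl Grignard reagent 10 (not isolated)
Conditions: Mg, THF, reflux; then 9, 0 °C; aq NH4Cl
Reagents that add atoms: none
Why: Formation of the α-silylvinyl Grignard reagent and its 1,2-addition to the aldehyde; the carbinol centre is racemic and is removed in step 7.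

Step 7
Reactants: 11 2-(trimethylsilyl)pent-1-en-3-ol
Product: 12 2-(trimethylsilyl)pent-1-en-3-one
Conditions: CrO3, H2SO4, H2O, acetone, 0 °C
Reagents that add atoms: none
Why: Jones oxidation of a secondary allylic alcohol; the vinylsilane tolerates brief contact with cold aqueous acid, and the enone is distilled and used fresh because it polymerises on standing.

Step 8
Reactants: 7 (S)-4-{[(tert-butyldimethylsilyl)oxy]methyl}-2-methylcyclohex-2-en-1-one; 13 but-3-en-1-ylmagnesium bromide; 12 2-(trimethylsilyl)pent-1-en-3-one
Product: 16 (2S,3R,4S)-3-(but-3-en-1-yl)-4-{[(tert-butyldimethylsilyl)oxy]methyl}-2-methyl-2-(3-oxopentyl)cyclohexan-1-one, via magnesium enolate 14 (not isolated), via silyl diketone 15 (not isolated)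
Conditions: 13, CuBr·SMe2 (cat.), THF, −78 to −40 °C; then 12, −78 to −20 °C; aq NH4Cl; then K2CO3 (cat.), MeOH, 0 °C
Reagents that add atoms: none
Why: Transmetalation of 13 to monovalent copper gives a butenylcuprate that adds 1,4 to 7 (π-complex, trivalent copper β-adduct, reductive elimination) and leaves the bromomagnesium enolate 14 with its double bond fixed between C5 and C10; 14 then adds in Michael fashion to silyl enone 12, whose silicon stabilises the new α-carbanion and slows polymerisation and proton return, and methanolysis removes the silyl group from 15 to leave 16. The closest known reaction type is organocopper conjugate addition to 2-methylcyclohex-2-enones with capture of the enolate by α-silyl vinyl ketones, the first half of a Robinson annulation. No ring closes here; the step forms C9–C11 and C1–C10. C9 is controlled by C8: the cuprate attacks anti to the silyloxymethyl arm, which gives the 8,9-trans relation. C10 is controlled by the new C9 chain: to avoid allylic 1,2-strain with the C10 methyl the chain stands pseudoaxial in 14 and the acceptor enters axially on the opposite face, so C1 ends trans to C11 and the methyl cis to it. The step needs 1,4- over 1,2-addition (copper), an enolate that does not equilibrate (low temperature, no proton source) and the two facial selectivities named. The less secure of these is the one at C10, because in the reactive conformer the C8 arm is axial on the face that must be attacked.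

Step 9
Reactants: 16 (2S,3R,4S)-3-(but-3-en-1-yl)-4-{[(tert-butyldimethylsilyl)oxy]methyl}-2-methyl-2-(3-oxopentyl)cyclohexan-1-one
Product: 17 (4aS,5R,6S)-5-(but-3-en-1-yl)-6-{[(tert-butyldimethylsilyl)oxy]methyl}-1,4a-dimethyl-4,4a,5,6,7,8-hexahydronaphthalen-2(3H)-one
Conditions: NaOMe, MeOH, rt to 60 °C
Reagents that add atoms: none
Why: Intramolecular aldol condensation, the second half of a Robinson annulation (6-enolexo-exo-trig attack of the C4 enolate on the C5 carbonyl, then E1cB loss of water); bridged ketols from the C6 enolate revert and only the fused ketol can dehydrate. No stereocentre is α to a carbonyl except quaternary C10, so nothing epimerises.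

Step 10
Reactants: 17 (4aS,5R,6S)-5-(but-3-en-1-yl)-6-{[(tert-butyldimethylsilyl)oxy]methyl}-1,4a-dimethyl-4,4a,5,6,7,8-hexahydronaphthalen-2(3H)-one
Product: 19 (4aS,5R,6S,8aS)-5-(but-3-en-1-yl)-6-{[(tert-butyldimethylsilyl)oxy]methyl}-1,1,4a-trimethyloctahydronaphthalen-2(1H)-one, via lithium enolate 18 (not isolated)
Conditions: Li, NH3(l), THF, t-BuOH (1 equiv), −78 °C; isoprene; then MeI, −78 to −33 °C
Reagents that add atoms: iodomethane, CI
Why: Dissolving-metal conjugate reduction followed by alkylation of the regiospecific enolate (reductive alkylation): two electrons and one proton give enolate 18, and MeI alkylates C4 to complete the gem-dimethyl group. C5 is protonated on the face opposite the angular methyl, through the chair-like trans-fused carbanion, which sets the trans ring fusion (5S). The isolated alkene and the silyl ether are inert.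

Step 11
Reactants: 19 (4aS,5R,6S,8aS)-5-(but-3-en-1-yl)-6-{[(tert-butyldimethylsilyl)oxy]methyl}-1,1,4a-trimethyloctahydronaphthalen-2(1H)-one
Product: 20 (2R,4aS,5R,6S,8aS)-5-(but-3-en-1-yl)-6-{[(tert-butyldimethylsilyl)oxy]methyl}-1,1,4a-trimethyldecahydronaphthalen-2-ol
Conditions: NaBH4, MeOH, 0 °C
Reagents that add atoms: none
Why: Hydride reduction of a 4,4-dimethyl-3-ketone: the small reagent attacks axially, on the face away from the axial C4 methyl, and gives the equatorial alcohol (3R), cis to C20.

Step 12
Reactants: 20 (2R,4aS,5R,6S,8aS)-5-(but-3-en-1-yl)-6-{[(tert-butyldimethylsilyl)oxy]methyl}-1,1,4a-trimethyldecahydronaphthalen-2-ol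
Product: 21 tert-butyl{[(2R,4aS,5R,6S,8aS)-5-(but-3-en-1-yl)-6-{[(tert-butyldimethylsilyl)oxy]methyl}-1,1,4a-trimethyldecahydronaphthalen-2-yl]oxy}dimethylsilane
Conditions: t-BuMe2SiOTf, 2,6-lutidine, CH2Cl2, 0 °C
Reagents that add atoms: tert-butyldimethylsilyl trifluoromethanesulfonate, CC(C)(C)[Si](C)(C)OS(=O)(=O)C(F)(F)F
Why: Silylation of a hindered neopentyl-type secondary alcohol needs the silyl triflate; the ether shields C3–OH from the amide base and the chloroformate of step 14.

Step 13
Reactants: 21 tert-butyl{[(2R,4aS,5R,6S,8aS)-5-(but-3-en-1-yl)-6-{[(tert-butyldimethylsilyl)oxy]methyl}-1,1,4a-trimethyldecahydronaphthalen-2-yl]oxy}dimethylsilane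
Product: 22 4-[(1R,2S,4aS,6R,8aS)-6-[(tert-butyldimethylsilyl)oxy]-2-{[(tert-butyldimethylsilyl)oxy]methyl}-5,5,8a-trimethyldecahydronaphthalen-1-yl]butan-2-one
Conditions: PdCl2 (cat.), CuCl (co-catalyst), O2 (1 atm), DMF/H2O, rt
Reagents that add atoms: water, O
Why: Wacker–Tsuji oxidation: Markovnikov hydroxypalladation of the terminal alkene by divalent palladium and β-hydride elimination give the methyl ketone, while the copper salt and oxygen return zerovalent palladium to the cycle. Both silyl ethers are expected to survive the aqueous DMF.

Step 14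
Reactants: 22 4-[(1R,2S,4aS,6R,8aS)-6-[(tert-butyldimethylsilyl)oxy]-2-{[(tert-butyldimethylsilyl)oxy]methyl}-5,5,8a-trimethyldecahydronaphthalen-1-yl]butan-2-one
Product: 25 methyl 5-[(1R,2S,4aS,6R,8aS)-6-[(tert-butyldimethylsilyl)oxy]-2-{[(tert-butyldimethylsilyl)oxy]methyl}-5,5,8a-trimethyldecahydronaphthalen-1-yl]pent-2-ynoate, via enol phosphate 23 (not isolated), via lithium acetylide 24 (not isolated)
Conditions: LiN(i-Pr)2 (1.1 equiv), THF, −78 °C; ClP(O)(OEt)2, −78 °C to rt; LiN(i-Pr)2 (2.5 equiv), −78 °C to rt; then ClCO2Me, −78 °C; aq NH4Cl at −78 °C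
Reagents that add atoms: methyl chloroformate, COC(=O)Cl
Why: Kinetic deprotonation on the methyl side and O-phosphorylation give 23; amide-induced β-elimination of the phosphate and deprotonation give acetylide 24, which is C-acylated by the chloroformate. Each operation is a known reaction type (terminal alkyne from a methyl ketone through its enol phosphate, carboxylation of a lithium acetylide) and they are run in one flask.

Step 15
Reactants: 25 methyl 5-[(1R,2S,4aS,6R,8aS)-6-[(tert-butyldimethylsilyl)oxy]-2-{[(tert-butyldimethylsilyl)oxy]methyl}-5,5,8a-trimethyldecahydronaphthalen-1-yl]pent-2-ynoate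
Product: 26 methyl (2Z)-5-[(1R,2S,4aS,6R,8aS)-6-[(tert-butyldimethylsilyl)oxy]-2-{[(tert-butyldimethylsilyl)oxy]methyl}-5,5,8a-trimethyldecahydronaphthalen-1-yl]-3-methylpent-2-enoate
Conditions: Me2CuLi (from CuI and MeLi), THF, −78 °C; MeOH, −78 °C; aq NH4Cl
Reagents that add atoms: lithium dimethylcuprate, [Li+].C[Cu-]C
Why: Syn-carbocupration of an alkynoate: methyl and copper add to the same side of the triple bond, methyl to C13, and protonation at −78 °C replaces copper with retention. H-14 is then cis to the new methyl and the ester cis to C12, which is the Z-isomer; the cold quench prevents the alkenylcopper from equilibrating through its allenolate.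

Step 16
Reactants: 26 methyl (2Z)-5-[(1R,2S,4aS,6R,8aS)-6-[(tert-butyldimethylsilyl)oxy]-2-{[(tert-butyldimethylsilyl)oxy]methyl}-5,5,8a-trimethyldecahydronaphthalen-1-yl]-3-methylpent-2-enoate
Product: 27 methyl (2Z)-5-[(1R,2S,4aS,6R,8aS)-6-hydroxy-2-(hydroxymethyl)-5,5,8a-trimethyldecahydronaphthalen-1-yl]-3-methylpent-2-enoate
Conditions: HF·pyridine, pyridine, THF, 0 °C to rt
Reagents that add atoms: none
Why: Fluoride-assisted cleavage of both Si–O bonds under weakly acidic conditions; a basic fluoride source is avoided because the primary alkoxide could add to C13 of the enoate.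

Step 17
Reactants: 27 methyl (2Z)-5-[(1R,2S,4aS,6R,8aS)-6-hydroxy-2-(hydroxymethyl)-5,5,8a-trimethyldecahydronaphthalen-1-yl]-3-methylpent-2-enoate
Product: 28 methyl (2Z)-5-[(1R,2S,4aS,6R,8aS)-2-formyl-6-hydroxy-5,5,8a-trimethyldecahydronaphthalen-1-yl]-3-methylpent-2-enoate
Conditions: TEMPO (cat.), PhI(OAc)2, CH2Cl2, rt
Reagents that add atoms: none
Why: Oxoammonium (TEMPO) oxidation with PhI(OAc)2 as terminal oxidant is selective for primary over secondary alcohols and stops at the aldehyde in the absence of water; the C3 carbinol is in addition neopentylic. The medium is free of base, so C8 is not epimerised and the aldehyde enolate cannot add to the enoate.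

## Compound list

1 | 4-(hydroxymethyl)cyclohexan-1-one | O=C1CCC(CO)CC1 | starting material
2 | 4-{[(tert-butyldimethylsilyl)oxy]methyl}cyclohexan-1-one | O=C1CCC(CO[Si](C)(C)C(C)(C)C)CC1 | intermediate
3 | lithium (S)-4-{[(tert-butyldimethylsilyl)oxy]methyl}cyclohex-1-en-1-olate | [Li]OC1=CC[C@@H](CO[Si](C)(C)C(C)(C)C)CC1 | intermediate
4 | (S)-tert-butyldimethyl({4-[(trimethylsilyl)oxy]cyclohex-3-en-1-yl}methoxy)silane | C[Si](C)(C)OC1=CC[C@@H](CO[Si](C)(C)C(C)(C)C)CC1 | intermediate
5 | (S)-4-{[(tert-butyldimethylsilyl)oxy]methyl}cyclohex-2-en-1-one | O=C1C=C[C@@H](CO[Si](C)(C)C(C)(C)C)CC1 | intermediate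
6 | (S)-4-{[(tert-butyldimethylsilyl)oxy]methyl}-2-iodocyclohex-2-en-1-one | O=C1C(I)=C[C@@H](CO[Si](C)(C)C(C)(C)C)CC1 | intermediate
7 | (S)-4-{[(tert-butyldimethylsilyl)oxy]methyl}-2-methylcyclohex-2-en-1-one | CC1=C[C@@H](CO[Si](C)(C)C(C)(C)C)CCC1=O | intermediate
8 | (1-bromovinyl)trimethylsilane | C=C(Br)[Si](C)(C)C | starting material
9 | propanal | CCC=O | starting material
10 | [1-(trimethylsilyl)vinyl]magnesium bromide | C=C([Mg]Br)[Si](C)(C)C | intermediate
11 | 2-(trimethylsilyl)pent-1-en-3-ol (racemic) | CCC(O)C(=C)[Si](C)(C)C | intermediate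
12 | 2-(trimethylsilyl)pent-1-en-3-one | CCC(=O)C(=C)[Si](C)(C)C | intermediate
13 | but-3-en-1-ylmagnesium bromide | C=CCC[Mg]Br | starting material
14 | bromomagnesium (3R,4S)-3-(but-3-en-1-yl)-4-{[(tert-butyldimethylsilyl)oxy]methyl}-2-methylcyclohex-1-en-1-olate | C=CCC[C@@H]1[C@@H](CO[Si](C)(C)C(C)(C)C)CCC(O[Mg]Br)=C1C | intermediate
15 | (2S,3R,4S)-3-(but-3-en-1-yl)-4-{[(tert-butyldimethylsilyl)oxy]methyl}-2-methyl-2-[3-oxo-2-(trimethylsilyl)pentyl]cyclohexan-1-one (both epimers at the silylated carbon) | C=CCC[C@@H]1[C@@H](CO[Si](C)(C)C(C)(C)C)CCC(=O)[C@@]1(C)CC([Si](C)(C)C)C(=O)CC | intermediate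
16 | (2S,3R,4S)-3-(but-3-en-1-yl)-4-{[(tert-butyldimethylsilyl)oxy]methyl}-2-methyl-2-(3-oxopentyl)cyclohexan-1-one | C=CCC[C@@H]1[C@@H](CO[Si](C)(C)C(C)(C)C)CCC(=O)[C@@]1(C)CCC(=O)CC | intermediate
17 | (4aS,5R,6S)-5-(but-3-en-1-yl)-6-{[(tert-butyldimethylsilyl)oxy]methyl}-1,4a-dimethyl-4,4a,5,6,7,8-hexahydronaphthalen-2(3H)-one | C=CCC[C@@H]1[C@@H](CO[Si](C)(C)C(C)(C)C)CCC2=C(C)C(=O)CC[C@@]12C | intermediate
18 | lithium (4aS,5R,6S,8aS)-5-(but-3-en-1-yl)-6-{[(tert-butyldimethylsilyl)oxy]methyl}-1,4a-dimethyl-3,4,4a,5,6,7,8,8a-octahydronaphthalen-2-olate | C=CCC[C@@H]1[C@@H](CO[Si](C)(C)C(C)(C)C)CC[C@@H]2C(C)=C(O[Li])CC[C@@]12C | intermediate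
19 | (4aS,5R,6S,8aS)-5-(but-3-en-1-yl)-6-{[(tert-butyldimethylsilyl)oxy]methyl}-1,1,4a-trimethyloctahydronaphthalen-2(1H)-one | C=CCC[C@@H]1[C@@H](CO[Si](C)(C)C(C)(C)C)CC[C@@H]2C(C)(C)C(=O)CC[C@@]12C | intermediate
20 | (2R,4aS,5R,6S,8aS)-5-(but-3-en-1-yl)-6-{[(tert-butyldimethylsilyl)oxy]methyl}-1,1,4a-trimethyldecahydronaphthalen-2-ol | C=CCC[C@@H]1[C@@H](CO[Si](C)(C)C(C)(C)C)CC[C@@H]2C(C)(C)[C@H](O)CC[C@@]12C | intermediate
21 | tert-butyl{[(2R,4aS,5R,6S,8aS)-5-(but-3-en-1-yl)-6-{[(tert-butyldimethylsilyl)oxy]methyl}-1,1,4a-trimethyldecahydronaphthalen-2-yl]oxy}dimethylsilane | C=CCC[C@@H]1[C@@H](CO[Si](C)(C)C(C)(C)C)CC[C@@H]2C(C)(C)[C@H](O[Si](C)(C)C(C)(C)C)CC[C@@]12C | intermediate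
22 | 4-[(1R,2S,4aS,6R,8aS)-6-[(tert-butyldimethylsilyl)oxy]-2-{[(tert-butyldimethylsilyl)oxy]methyl}-5,5,8a-trimethyldecahydronaphthalen-1-yl]butan-2-one | CC(=O)CC[C@@H]1[C@@H](CO[Si](C)(C)C(C)(C)C)CC[C@@H]2C(C)(C)[C@H](O[Si](C)(C)C(C)(C)C)CC[C@@]12C | intermediate
23 | 4-[(1R,2S,4aS,6R,8aS)-6-[(tert-butyldimethylsilyl)oxy]-2-{[(tert-butyldimethylsilyl)oxy]methyl}-5,5,8a-trimethyldecahydronaphthalen-1-yl]but-1-en-2-yl diethyl phosphate | C=C(OP(=O)(OCC)OCC)CC[C@@H]1[C@@H](CO[Si](C)(C)C(C)(C)C)CC[C@@H]2C(C)(C)[C@H](O[Si](C)(C)C(C)(C)C)CC[C@@]12C | intermediate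
24 | {4-[(1R,2S,4aS,6R,8aS)-6-[(tert-butyldimethylsilyl)oxy]-2-{[(tert-butyldimethylsilyl)oxy]methyl}-5,5,8a-trimethyldecahydronaphthalen-1-yl]but-1-yn-1-yl}lithium | [Li]C#CCC[C@@H]1[C@@H](CO[Si](C)(C)C(C)(C)C)CC[C@@H]2C(C)(C)[C@H](O[Si](C)(C)C(C)(C)C)CC[C@@]12C | intermediate
25 | methyl 5-[(1R,2S,4aS,6R,8aS)-6-[(tert-butyldimethylsilyl)oxy]-2-{[(tert-butyldimethylsilyl)oxy]methyl}-5,5,8a-trimethyldecahydronaphthalen-1-yl]pent-2-ynoate | COC(=O)C#CCC[C@@H]1[C@@H](CO[Si](C)(C)C(C)(C)C)CC[C@@H]2C(C)(C)[C@H](O[Si](C)(C)C(C)(C)C)CC[C@@]12C | intermediate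
26 | methyl (2Z)-5-[(1R,2S,4aS,6R,8aS)-6-[(tert-butyldimethylsilyl)oxy]-2-{[(tert-butyldimethylsilyl)oxy]methyl}-5,5,8a-trimethyldecahydronaphthalen-1-yl]-3-methylpent-2-enoate | COC(=O)/C=C(/C)CC[C@@H]1[C@@H](CO[Si](C)(C)C(C)(C)C)CC[C@@H]2C(C)(C)[C@H](O[Si](C)(C)C(C)(C)C)CC[C@@]12C | intermediate
27 | methyl (2Z)-5-[(1R,2S,4aS,6R,8aS)-6-hydroxy-2-(hydroxymethyl)-5,5,8a-trimethyldecahydronaphthalen-1-yl]-3-methylpent-2-enoate | COC(=O)/C=C(/C)CC[C@@H]1[C@@H](CO)CC[C@@H]2C(C)(C)[C@H](O)CC[C@@]12C | intermediate
28 | methyl (2Z)-5-[(1R,2S,4aS,6R,8aS)-2-formyl-6-hydroxy-5,5,8a-trimethyldecahydronaphthalen-1-yl]-3-methylpent-2-enoate | COC(=O)/C=C(/C)CC[C@@H]1[C@@H](C=O)CC[C@@H]2C(C)(C)[C@H](O)CC[C@@]12C | target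

## Step count and least certain steps

Total: 17 steps. Longest linear sequence: 15 steps (1 to 28 through steps 1–5 and 8–17); steps 6 and 7 form the side branch to 12.

**Step 8 (key step).** Two processes are most likely to fail. The first is proton transfer to the hindered, tetrasubstituted enolate 14 from the acceptor or the adduct, which would return the simple conjugate adduct and oligomers of 12. The second is loss of facial selectivity at C10, because the C8 arm is axial on the face the acceptor must use when the C9 chain is pseudoaxial. The fallback sets out from enone 7 and comes back at diketone 16. The copper-catalysed addition of 13 is run in the presence of Me3SiCl, so that the enolate is captured and isolated as tert-butyl{[(1S,2R)-2-(but-3-en-1-yl)-3-methyl-4-[(trimethylsilyl)oxy]cyclohex-3-en-1-yl]methoxy}dimethylsilane F1. This neutral enol ether is then joined to pent-1-en-3-one under BF3·OEt2 in CH2Cl2 at −78 °C (Mukaiyama–Michael addition), and aqueous work-up gives 16. No basic enolate is present, so proton transfer is excluded; the facial question at C10 remains.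

**Step 2.** Enantioselection may be incomplete, through competing removal of the other enantiotopic hydrogen or through equilibration of 3 before silylation; every later compound would carry the minor enantiomer. The fallback sets out from enone 7 of insufficient purity and returns the same compound 7: the enantiomers are separated by preparative chromatography on a chiral stationary phase. The source of enantiopurity changes from induction to resolution, and no new compound is made (F0).

**Step 10.** Proton exchange between enolate 18, the ketone product and amide in ammonia can scramble the enolate, giving unmethylated ketone, C2-methylation or polymethylation; over-reduction of the ketone is also possible. The fallback sets out from enone 17 and comes back at enolate 18. After the reduction the enolate is silylated (Me3SiCl, Et3N) and isolated as {[(4aS,5R,6S,8aS)-5-(but-3-en-1-yl)-6-{[(tert-butyldimethylsilyl)oxy]methyl}-1,4a-dimethyl-3,4,4a,5,6,7,8,8a-octahydronaphthalen-2-yl]oxy}trimethylsilane F2. MeLi in THF regenerates 18 free of ammonia and amide, and MeI with DMPU as cosolvent gives 19.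

**Step 14.** Enolisation of 22 toward C12 in place of the methyl group would lead to internal alkyne or allene. Diisopropylamine may also add to the ynoate during the quench. The fallback sets out from alkene 21 and comes back at ynoate 25, replacing steps 13 and 14. Ozonolysis (O3, CH2Cl2, −78 °C; PPh3) gives 3-[(1R,2S,4aS,6R,8aS)-6-[(tert-butyldimethylsilyl)oxy]-2-{[(tert-butyldimethylsilyl)oxy]methyl}-5,5,8a-trimethyldecahydronaphthalen-1-yl]propanal F3. Dimethyl (1-diazo-2-oxopropyl)phosphonate with K2CO3 in MeOH (Ohira–Bestmann homologation) gives tert-butyl{[(1R,2S,4aS,6R,8aS)-1-(but-3-yn-1-yl)-6-[(tert-butyldimethylsilyl)oxy]-5,5,8a-trimethyldecahydronaphthalen-2-yl]methoxy}dimethylsilane F4. n-BuLi followed by ClCO2Me then gives 25.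

**Step 17.** Competing oxidation of the C3 carbinol or over-oxidation of the aldehyde would erode chemoselectivity. The fallback sets out from 26 and comes back at 28. Buffered HF·pyridine at 0 °C removes only the primary silyl ether and gives methyl (2Z)-5-[(1R,2S,4aS,6R,8aS)-6-[(tert-butyldimethylsilyl)oxy]-2-(hydroxymethyl)-5,5,8a-trimethyldecahydronaphthalen-1-yl]-3-methylpent-2-enoate F5. Dess–Martin periodinane gives methyl (2Z)-5-[(1R,2S,4aS,6R,8aS)-6-[(tert-butyldimethylsilyl)oxy]-2-formyl-5,5,8a-trimethyldecahydronaphthalen-1-yl]-3-methylpent-2-enoate F6. Aqueous HF in MeCN then frees the hindered secondary alcohol to give 28.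

## Further compounds

F1 | step 8 | tert-butyl{[(1S,2R)-2-(but-3-en-1-yl)-3-methyl-4-[(trimethylsilyl)oxy]cyclohex-3-en-1-yl]methoxy}dimethylsilane | C=CCC[C@@H]1[C@@H](CO[Si](C)(C)C(C)(C)C)CCC(O[Si](C)(C)C)=C1C
F0 | step 2 | none | none
F2 | step 10 | {[(4aS,5R,6S,8aS)-5-(but-3-en-1-yl)-6-{[(tert-butyldimethylsilyl)oxy]methyl}-1,4a-dimethyl-3,4,4a,5,6,7,8,8a-octahydronaphthalen-2-yl]oxy}trimethylsilane | C=CCC[C@@H]1[C@@H](CO[Si](C)(C)C(C)(C)C)CC[C@@H]2C(C)=C(O[Si](C)(C)C)CC[C@@]12C
F3 | step 14 | 3-[(1R,2S,4aS,6R,8aS)-6-[(tert-butyldimethylsilyl)oxy]-2-{[(tert-butyldimethylsilyl)oxy]methyl}-5,5,8a-trimethyldecahydronaphthalen-1-yl]propanal | O=CCC[C@@H]1[C@@H](CO[Si](C)(C)C(C)(C)C)CC[C@@H]2C(C)(C)[C@H](O[Si](C)(C)C(C)(C)C)CC[C@@]12C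
F4 | step 14 | tert-butyl{[(1R,2S,4aS,6R,8aS)-1-(but-3-yn-1-yl)-6-[(tert-butyldimethylsilyl)oxy]-5,5,8a-trimethyldecahydronaphthalen-2-yl]methoxy}dimethylsilane | C#CCC[C@@H]1[C@@H](CO[Si](C)(C)C(C)(C)C)CC[C@@H]2C(C)(C)[C@H](O[Si](C)(C)C(C)(C)C)CC[C@@]12C
F5 | step 17 | methyl (2Z)-5-[(1R,2S,4aS,6R,8aS)-6-[(tert-butyldimethylsilyl)oxy]-2-(hydroxymethyl)-5,5,8a-trimethyldecahydronaphthalen-1-yl]-3-methylpent-2-enoate | COC(=O)/C=C(/C)CC[C@@H]1[C@@H](CO)CC[C@@H]2C(C)(C)[C@H](O[Si](C)(C)C(C)(C)C)CC[C@@]12C
F6 | step 17 | methyl (2Z)-5-[(1R,2S,4aS,6R,8aS)-6-[(tert-butyldimethylsilyl)oxy]-2-formyl-5,5,8a-trimethyldecahydronaphthalen-1-yl]-3-methylpent-2-enoate | COC(=O)/C=C(/C)CC[C@@H]1[C@@H](C=O)CC[C@@H]2C(C)(C)[C@H](O[Si](C)(C)C(C)(C)C)CC[C@@]12C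
A1 | alternative 1 | tert-butyldimethylsilyl ether of the trans-anti-trans 1,1,4a,7-tetramethyl-1,2,3,4,4a,4b,5,6,8a,9,10,10a-dodecahydrophenanthren-2-ol (alkene at C13=C14 in labdane numbering) | CC1=C[C@H]2CC[C@@H]3C(C)(C)[C@H](O[Si](C)(C)C(C)(C)C)CC[C@@]3(C)[C@@H]2CC1
A2 | alternative 2 | (4aS,5R,6S)-6-{[(tert-butyldimethylsilyl)oxy]methyl}-5-ethenyl-1,4a-dimethyl-5,6,7,8-tetrahydronaphthalen-2(4aH)-one | C=C[C@@H]1[C@@H](CO[Si](C)(C)C(C)(C)C)CCC2=C(C)C(=O)C=C[C@@]12C
A3 | alternative 3 | methyl (2Z)-5-[(1R,2S,4aS,6R,8aS)-6-[(tert-butyldimethylsilyl)oxy]-2-(dimethoxymethyl)-5,5,8a-trimethyldecahydronaphthalen-1-yl]-3-methylpent-2-enoate | COC(=O)/C=C(/C)CC[C@@H]1[C@@H](C(OC)OC)CC[C@@H]2C(C)(C)[C@H](O[Si](C)(C)C(C)(C)C)CC[C@@]12C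
A4 | alternative 3 | andrographolide, (3E,4S)-3-{2-[(1R,4aS,5R,6R,8aS)-6-hydroxy-5-(hydroxymethyl)-5,8a-dimethyl-2-methylidenedecahydronaphthalen-1-yl]ethylidene}-4-hydroxyoxolan-2-one | C[C@@]12CC[C@H]([C@@]([C@H]1CCC(=C)[C@H]2C/C=C/3\[C@@H](COC3=O)O)(C)CO)O
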